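## Analysis of the target

The target, 5-henicosyl-1H-pyrrole-2-carbaldehyde 9, is a single 1H-pyrrole ring with a formyl group at C2 and an unbranched 21-carbon chain at C5; N1, C3 and C4 carry only hydrogen. It has no stereocentre and no double-bond geometry, so the problem is one of connectivity and regiochemistry. The sensitive parts are the electron-rich pyrrole nucleus, which oligomerises under acid and oxidises easily while no acceptor is attached, the free N–H, and the aldehyde, which is fairly robust once in place because it is a vinylogous formamide. The first difficulty is that C2 and C5 must receive different substituents without C3 or C4 isomers, which electrophilic substitution of a preformed pyrrole does not guarantee. The second is that every intermediate carrying the C21 chain is a non-polar wax that dissolves poorly in polar media, which limits solvents and purification. The plan rests on one feature: the formyl carbon, C2, C3, C4, C5 and the 21 chain carbons form one unbranched string of 26 carbons, bridged only by N1 between C2 and C5. A conjugated diyne across C2 to C5 of that string, plus one molecule of ammonia, has exactly the atoms and oxidation level of the pyrrole, so the ring can be closed by two C–N bonds with no redox step while the formyl carbon travels as an acetal at its final oxidation level.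

## Retrosynthetic reasoning

**9 to 8.** The last operation is the unmasking of the formyl group, so 9 is traced back to its diethyl acetal, 2-(diethoxymethyl)-5-henicosyl-1H-pyrrole 8. No skeletal bond is cut; only the C=O on the carbon attached to C2 is exchanged for two C–O single bonds. A free aldehyde conjugated to a diyne would be a strong Michael acceptor and would condense with the nitrogen source, so it must stay masked until the ring exists. The forward step is a mild acid hydrolysis. Because an N-unsubstituted pyrrol-2-yl acetal ionises very easily, 8 is planned as a compound that is formed and hydrolysed in the same flask.

**8 to 7.** Both ring C–N bonds, N1–C2 and N1–C5, are cut. This is preferred over any C–C cut of the ring because it leaves the whole carbon skeleton as one linear chain, 1,1-diethoxyhexacosa-2,4-diyne 7, and it makes the 2,5-pattern a consequence of connectivity: a nitrogen that bridges the two outer carbons of a 1,3-diyne can only give this isomer. The chain numbering of 7 and the ring numbering coincide for C2 to C5. The forward reaction has to add one nitrogen atom at the amine oxidation level across the diyne under monovalent copper catalysis: an intermolecular hydroamination at C2 or C5, then a 5-endo-dig closure onto the remaining alkyne, then aromatisation.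

**7 to 4 and 6.** The central sp–sp bond C3–C4 is cut. It is the only C–C bond of the diyne that a coupling of two alkynes can form, and it divides 7 into a C23 piece, tricos-1-yne 4, and a C3 piece, 3-bromo-1,1-diethoxyprop-2-yne 6, that already holds the acetal. The forward reaction must join two alkynyl carbons of like polarity, which requires one partner as the copper acetylide and the other as the haloalkyne, and it must favour the cross-product over both symmetric dimers.

**6 to 5.** The C–Br bond is cut, leading to commercial 3,3-diethoxyprop-1-yne 5. The forward step is an electrophilic bromination of the terminal alkyne carbon that leaves the acetal intact.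

**4 to 2 and 3.** The terminal alkyne carbon is cut from the chain, giving docosanal 2 and the one-carbon donor dimethyl (1-diazo-2-oxopropyl)phosphonate 3. A one-carbon homologation of an aldehyde is preferred over alkylation of an acetylide, because the latter would need an odd-numbered C21 alkyl halide, whereas the even-numbered C22 series is a commodity.

**2 to 1.** The aldehyde is traced to docosan-1-ol 1 by adjustment of the oxidation level at C1; the forward step is a selective oxidation that stops at the aldehyde.

## Alternatives that were turned down

**Alternative 1:** Only the N1–C5 bond is cut; C2 keeps its nitrogen as an azide and its substituent as a methyl ester. The open-chain precursor, methyl (2Z,4E)-2-azidohexacosa-2,4-dienoate A1, would come from base-mediated condensation of (E)-tetracos-2-enal A2, a two-carbon homologue of 2, with methyl azidoacetate A3. In the key step A1 loses N2 under ZnI2 or Rh2(O2CC3F7)4 catalysis and the remaining nitrogen bonds to C5, giving methyl 5-henicosyl-1H-pyrrole-2-carboxylate A4.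
- For it: the closure to A4 runs at or near room temperature, delivers the N–H pyrrole directly and cannot give another substitution pattern. On the ring closure itself it is stronger than the chosen route, whose closure needs heat, pressure and a nitrogen partner less well documented than primary amines.
- Against it: in A4 the C2 substituent arrives one oxidation level too high. The ester must be reduced to (5-henicosyl-1H-pyrrol-2-yl)methanol A5 and then re-oxidised to 9, and A5 is a carbinol that ionises to an azafulvene and oligomerises. The condensation of A3 with an enolisable aliphatic enal is usually the weak step, because γ-deprotonation and base-induced decomposition of the azide compete. A2 costs extra steps, and organic azides are unwelcome on scale.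
- Comparison: counted from 1 the sequence is six to seven steps against five. The chosen strategy offers redox economy in its place: the formyl carbon is never above or below its final oxidation level after the chain is assembled, and no azide is handled.

**Alternative 2:** The bond between C5 and the first chain carbon is cut. Docosanoic acid A6 would be converted into its N-hydroxyphthalimide ester, 1,3-dioxoisoindolin-2-yl docosanoate A7. A7 would then be coupled with tert-butyl 2-bromo-5-formyl-1H-pyrrole-1-carboxylate A8 using NiBr2(dimethoxyethane) and 4,4'-di-tert-butyl-2,2'-bipyridine under zinc or cathodic reduction. Loss of CO2 gives a primary C21 radical that is captured at nickel, and the product is tert-butyl 2-formyl-5-henicosyl-1H-pyrrole-1-carboxylate A9.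
- For it: it is the most convergent plan, A6 is the cheapest C22 source and is used directly, and ring and aldehyde are in place from the start. In convergence, and probably in step count on the lipid side, it is stronger than the chosen route.
- Against it: A8 is not a simple compound. Electrophilic bromination of 1H-pyrrole-2-carbaldehyde A10 goes mainly to C4, so the 5-bromo isomer cannot be taken from A10 directly and needs an indirect route plus N-protection. The reacting carbon of A8 is flanked by the N-Boc group and its C–Br bond is not strongly activated. Primary alkyl radicals from esters such as A7 couple best with aryl iodides, and hydrodehalogenation, chain dimerisation and chain reduction consume both partners. A free aldehyde must survive zinc and low-valent nickel, and removal of the Boc group from A9 follows.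
- Comparison: the chosen strategy cannot give C3 or C4 isomers, because the pattern is written into the chain, and its C–C bond formation is a long-established coupling of two stable, purifiable partners.

**Alternative 3:** Both C–N bonds are cut, and then the C4–C5 bond of the resulting 1,4-diketone. Docosanal 2, as its Breslow intermediate from a thiazolium salt and an amine base, would add 1,4 to 1,1-dimethoxybut-3-en-2-one A11 to give 1,1-dimethoxyhexacosane-2,5-dione A12. Paal–Knorr condensation of A12 with an ammonium salt would give 2-(dimethoxymethyl)-5-henicosyl-1H-pyrrole A13, and acid would convert A13 into 9.
- For it: Paal–Knorr closure with ammonia is the textbook route to N–H pyrroles and is more assured than copper-catalysed addition of ammonia to a diyne, so on ring closure it is stronger. It needs no homologation of 2, is at least as short on the lipid side, and has the same redox economy.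
- Against it: A11 is an unhindered, doubly activated vinyl ketone that polymerises under the amine base, is not a stock chemical and must be made and used fresh. Acyloin self-condensation of 2 competes. A12 has an acidic C3 methylene and two ketones, so intramolecular aldol condensation to a cyclopentenone is open under the basic conditions of its formation. The ketone next to the acetal is hindered in the Paal–Knorr step.
- Comparison: the chosen strategy places its uncertainty in the ring closure instead of the C–C bond formation. In exchange its coupling partners 4 and 6 are stable to their own coupling conditions, and 7 has no acidic or electrophilic site through which it could react with itself.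

Key step: step 4

Remark on the chemistry: the target has no stereogenic element; 8 is treated as a labile in-flask intermediate and hydrolysed without isolation, which merges ring closure and unmasking into one operation.

## Route

**Step 1**
Reactants: 1 docosan-1-ol
Product: 2 docosanal
Conditions: TEMPO (10 mol %), PhI(OAc)2 (1.1 equiv), CH2Cl2, 30–35 °C
Reagents that add atoms: none
Why: Oxoammonium-mediated (TEMPO) oxidation with PhI(OAc)2 as terminal oxidant should stop at the aldehyde in the absence of water, and gentle warming keeps the long-chain alcohol dissolved. The aldehyde is used without storage to avoid air oxidation and trimerisation.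

**Step 2**
Reactants: 2 docosanal; 3 dimethyl (1-diazo-2-oxopropyl)phosphonate
Product: 4 tricos-1-yne
Conditions: K2CO3 (2 equiv), MeOH/THF 1:1, 0 °C → rt
Reagents that add atoms: none
Why: Ohira–Bestmann variant of the Seyferth–Gilbert homologation: methanolysis of the acetyl group of 3 releases the diazomethylphosphonate anion, which olefinates 2 in a Horner–Wadsworth–Emmons sense, and loss of N2 followed by a 1,2-hydrogen shift in the alkylidene carbene gives the terminal alkyne with one added carbon. The mild carbonate base tolerates the enolisable aldehyde, and THF keeps the waxy substrate in solution.

**Step 3**
Reactants: 5 3,3-diethoxyprop-1-yne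
Product: 6 3-bromo-1,1-diethoxyprop-2-yne
Conditions: NBS (1.1 equiv), AgNO3 (10 mol %), acetone, rt, dark
Reagents that add atoms: N-bromosuccinimide, O=C1CCC(=O)N1Br
Why: Silver-catalysed electrophilic bromination of a terminal alkyne with NBS proceeds through the silver acetylide under nearly neutral conditions, so the diethyl acetal should survive. The bromoalkyne is kept cold and in solution and used promptly in step 4.

**Step 4**
Reactants: 4 tricos-1-yne; 6 3-bromo-1,1-diethoxyprop-2-yne
Product: 7 1,1-diethoxyhexacosa-2,4-diyne
Conditions: CuCl (5 mol %), NH2OH·HCl (0.3 equiv), n-BuNH2 (3 equiv), THF/MeOH/H2O, argon, 0 °C → rt, 6 (1.2 equiv) added slowly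
Reagents that add atoms: none
Why: The reaction is the Cadiot–Chodkiewicz coupling, which is also the closest known reaction type. The amine deprotonates copper-bound 4 to the monovalent copper acetylide, the C–Br bond of 6 adds oxidatively to it, and reductive elimination from the trivalent copper bis(alkynyl) species forms the sp–sp bond that becomes C3–C4 of the pyrrole and returns monovalent copper. No ring is closed and no stereocentre is formed; the step joins the C23 and C3 pieces into the complete unbranched C26 chain with the diyne across C2 to C5. The selectivity required is hetero-coupling over the two homo-couplings. Hydroxylamine keeps the copper monovalent, which shuts down oxidative Glaser dimerisation of 4. The acetal-bearing alkyne is used as the bromide because its C–Br bond is polarised by the inductively withdrawing acetal carbon and adds quickly to copper, and slow addition keeps its concentration low so that bromine–copper exchange and dimerisation of 6 stay minor. The diethyl acetal is inert to the amine medium and carries the formyl carbon at its final oxidation level, and THF and methanol keep the waxy alkyne in solution.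

**Step 5**
Reactants: 7 1,1-diethoxyhexacosa-2,4-diyne
Product: 9 5-henicosyl-1H-pyrrole-2-carbaldehyde, via pyrrole diethyl acetal 8 (not isolated)
Conditions: NH3 (large excess, sat. in EtOH/1,4-dioxane), CuCl (20 mol %), argon, sealed tube, 110 °C; evaporate; then 1 M aq. HCl, THF, 0 °C → rt
Reagents that add atoms: ammonia, N; water, O
Why: Copper-catalysed double hydroamination of a conjugated diyne, well established with primary amines and less documented with ammonia: nitrogen adds to an outer diyne carbon (C2 or C5) of the copper-activated system, the enamine closes 5-endo-dig onto the second alkyne and a proton shift aromatises, both orders of addition converging on 8 because nitrogen must bridge C2 and C5. Aqueous acid then hydrolyses the acetal through a pyrrole-stabilised azafulvenium ion, and the formyl group so formed deactivates the ring towards acid. 8 is not isolated because it loses ethanol easily, and any mixed acetal or aldimine formed from it hydrolyses to the same aldehyde.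

## Compound list

1 | docosan-1-ol | CCCCCCCCCCCCCCCCCCCCCCO | starting material
2 | docosanal | CCCCCCCCCCCCCCCCCCCCCC=O | intermediate
3 | dimethyl (1-diazo-2-oxopropyl)phosphonate | CC(=O)C(=[N+]=[N-])P(=O)(OC)OC | starting material
4 | tricos-1-yne | CCCCCCCCCCCCCCCCCCCCCC#C | intermediate
5 | 3,3-diethoxyprop-1-yne | CCOC(OCC)C#C | starting material
6 | 3-bromo-1,1-diethoxyprop-2-yne | CCOC(OCC)C#CBr | intermediate
7 | 1,1-diethoxyhexacosa-2,4-diyne | CCCCCCCCCCCCCCCCCCCCCC#CC#CC(OCC)OCC | intermediate
8 | 2-(diethoxymethyl)-5-henicosyl-1H-pyrrole | CCCCCCCCCCCCCCCCCCCCCc1ccc(C(OCC)OCC)[nH]1 | intermediate
9 | 5-henicosyl-1H-pyrrole-2-carbaldehyde | CCCCCCCCCCCCCCCCCCCCCc1ccc(C=O)[nH]1 | target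

## Step count and least certain steps

Total step count: 5. Longest linear sequence: 4 steps (steps 1, 2, 4 and 5, from 1 to 9); step 3 supplies the second coupling partner.

**Step 4 (key step).** The most likely failure is bromine–copper exchange between the acetylide of 4 and 6, followed by homo-coupling of either partner, together with slow turnover when the waxy alkyne separates from the amine-rich phase. The purified diyne may also polymerise in the solid state under light, so it is kept in the dark and used promptly. The fallback sets out from 2 and 5 and returns at 7. Docosanal 2 is converted by Corey–Fuchs olefination (CBr4, PPh3, CH2Cl2, 0 °C) into 1,1-dibromotricos-1-ene F1. F1 and 5 are then heated with Pd2(dba)3, tris(2-furyl)phosphine and Et3N in DMF at 80 °C under copper-free conditions. Zerovalent palladium inserts into the C–Br bond trans to the chain, and alkynylation gives (Z)-4-bromo-1,1-diethoxyhexacos-4-en-2-yne F2. F2 then loses HBr by anti elimination in the same flask to give 7. No haloalkyne and no copper acetylide is involved, so the homo-coupling channel is closed.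

**Step 5.** The most likely failure is a slow first addition of ammonia, which is a weak nucleophile and binds copper strongly, so that thermal oligomerisation of the diyne outruns ring closure. A second failure is loss of ethanol from the N-unsubstituted acetal and condensation of the resulting azafulvene before the acid is added. The fallback sets out from 7 and returns at 9. 7 is heated with 2,4-dimethoxybenzylamine and CuCl (10 mol %) at 100 °C, the established primary-amine version of the ring closure, to give 1-(2,4-dimethoxybenzyl)-2-(diethoxymethyl)-5-henicosyl-1H-pyrrole F3. F3 is an N-substituted acetal that can be chromatographed. Trifluoroacetic acid containing water and anisole then hydrolyses the acetal to 1-(2,4-dimethoxybenzyl)-5-henicosyl-1H-pyrrole-2-carbaldehyde F4. On warming, F4 cleaves at the benzylic N–C bond, because the O-protonated formylpyrrole is a good leaving group and anisole traps the benzyl cation, and this gives 9.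

**Step 3.** The most likely failure is partial cleavage of the acetal by the nitric acid released during silver-mediated bromination, and decomposition of the small, volatile bromoalkyne during concentration. The fallback sets out from 4 and 5 and returns at 7, with the roles of the partners exchanged. 4 is brominated (NBS, AgNO3 cat., acetone, rt) to 1-bromotricos-1-yne F5, a non-volatile wax without an acid-sensitive group. F5 is coupled with the terminal alkyne 5 under the conditions of step 4 to give 7 directly. The cost is that the more valuable C23 piece becomes the partner exposed to exchange-driven dimerisation.

**Step 2.** The most likely failure is incomplete conversion because the waxy aldehyde separates from the methanolic phase, and aldol self-condensation of 2 under carbonate when the olefination is slow. The fallback sets out from 2 and returns at 4. Wittig chloromethylenation of 2 with (chloromethyl)triphenylphosphonium chloride and KOt-Bu in THF at 0 °C gives 1-chlorotricos-1-ene F6 as an E/Z mixture. Treatment of F6 with n-BuLi (2.2 equiv, THF, 0 °C) and aqueous quench eliminates HCl from both isomers to give 4.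

## Further compounds

F1 | step 4 | 1,1-dibromotricos-1-ene | CCCCCCCCCCCCCCCCCCCCCC=C(Br)Br
F2 | step 4 | (Z)-4-bromo-1,1-diethoxyhexacos-4-en-2-yne | CCCCCCCCCCCCCCCCCCCCC/C=C(\Br)C#CC(OCC)OCC
F3 | step 5 | 1-(2,4-dimethoxybenzyl)-2-(diethoxymethyl)-5-henicosyl-1H-pyrrole | CCCCCCCCCCCCCCCCCCCCCc1ccc(C(OCC)OCC)n1Cc1ccc(OC)cc1OC
F4 | step 5 | 1-(2,4-dimethoxybenzyl)-5-henicosyl-1H-pyrrole-2-carbaldehyde | CCCCCCCCCCCCCCCCCCCCCc1ccc(C=O)n1Cc1ccc(OC)cc1OC
F5 | step 3 | 1-bromotricos-1-yne | CCCCCCCCCCCCCCCCCCCCCC#CBr
F6 | step 2 | 1-chlorotricos-1-ene (E/Z mixture) | CCCCCCCCCCCCCCCCCCCCCC=CCl
A1 | alternative 1 | methyl (2Z,4E)-2-azidohexacosa-2,4-dienoate | CCCCCCCCCCCCCCCCCCCCC/C=C/C=C(\N=[N+]=[N-])C(=O)OC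
A2 | alternative 1 | (E)-tetracos-2-enal | CCCCCCCCCCCCCCCCCCCCC/C=C/C=O
A3 | alternative 1 | methyl azidoacetate | COC(=O)CN=[N+]=[N-]
A4 | alternative 1 | methyl 5-henicosyl-1H-pyrrole-2-carboxylate | CCCCCCCCCCCCCCCCCCCCCc1ccc(C(=O)OC)[nH]1
A5 | alternative 1 | (5-henicosyl-1H-pyrrol-2-yl)methanol | CCCCCCCCCCCCCCCCCCCCCc1ccc(CO)[nH]1
A6 | alternative 2 | docosanoic acid | CCCCCCCCCCCCCCCCCCCCCC(=O)O
A7 | alternative 2 | 1,3-dioxoisoindolin-2-yl docosanoate | CCCCCCCCCCCCCCCCCCCCCC(=O)ON1C(=O)c2ccccc2C1=O
A8 | alternative 2 | tert-butyl 2-bromo-5-formyl-1H-pyrrole-1-carboxylate | CC(C)(C)OC(=O)n1c(Br)ccc1C=O
A9 | alternative 2 | tert-butyl 2-formyl-5-henicosyl-1H-pyrrole-1-carboxylate | CCCCCCCCCCCCCCCCCCCCCc1ccc(C=O)n1C(=O)OC(C)(C)C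
A10 | alternative 2 | 1H-pyrrole-2-carbaldehyde | O=Cc1ccc[nH]1
A11 | alternative 3 | 1,1-dimethoxybut-3-en-2-one | COC(OC)C(=O)C=C
A12 | alternative 3 | 1,1-dimethoxyhexacosane-2,5-dione | CCCCCCCCCCCCCCCCCCCCCC(=O)CCC(=O)C(OC)OC
A13 | alternative 3 | 2-(dimethoxymethyl)-5-henicosyl-1H-pyrrole | CCCCCCCCCCCCCCCCCCCCCc1ccc(C(OC)OC)[nH]1
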